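What is left over as Q, once E has taken its cut of the L turned over, is what you are asked to find for one charge in different vessels.

| flask | L | remark | time |
|---|---|---|---|
| noon | 0.20 M | one stirred flow tank at steady state, fed with the mixture as stated, mean residence time 25.0 h |  |
| autumn | 0.20 M | a single well-mixed tank run continuously and read at steady state, 5.0 h in it on average |  |
| dusk | 0.20 M | everything together in a closed stirred flask, run for 5.0 h | 5.0 h |

    L + 2 Q → 3 Q (k1 = 0.0078 /M²/s)
    L → Q (k2 = 1.8 × 10⁻⁵ /s)
    Q ⇌ E (K3 = 0.52, k3 = 3.1 × 10⁻⁴ /s)

- a doubled species enters its step squared and goes two at a time
- the stated concentrations are those of everything mixed, before any reaction; amounts are the same in each set-up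
- run time (dusk): 5.0 h

- the set-up with the highest amount of Q at the outlet or at the end, in percent of the L put in ("none" if the first two lie within 2 percentage points) (noon / autumn / dusk / none)
- amount of Q at the outlet or at the end, in percent of the L put in, noon
- amount of Q at the outlet or at the end, in percent of the L put in, autumn
- amount of Q at the outlet or at the end, in percent of the L put in, dusk

Let x be the fraction of the charge turned over, and build up the noon tank one process at a time. In a tank, the ratio of L turned over to L left equals what the steps do in one residence time. With the plain step L → Q by itself that ratio is 1.62, so x is 61.8 %, and that fraction is Q.

Autocatalysis adds a term, 28.1 times x squared. Setting x near one in that term gives about 96.7 %, which is more than the plain step gave.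

Now add E. Counting its forward rate and not the way back, Q goes to E with a half-life of 0.621 h, much shorter than the 25.0 h in the noon tank, so I treat Q and E as a rapid equilibrium. E stands at 0.52 of Q, and the part of the turned-over L that remains Q is 65.8 %. This is the free share.

The free share enters twice. Q is squared in the autocatalytic term, which shrinks to 12.2 times x squared. Putting x back into the balance over a few passes gives 92.3 %. The outlet then holds the free share of that as Q, 60.7 %, so E pulls Q well below the 96.7 % reckoned without it. The autumn tank and the dusk flask have 5.0 h against 25.0 h, so I expect noon to be best, and my reckoning goes no further.

The forecast also names noon, with 61.2 % for noon, a little above my figure, then 32.2 % for autumn and 23.5 % for dusk. It reasons that “about a third of the converted L sits as E”.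

The simulation gives noon as best, with 61.2 %, against 32.3 % for autumn and 23.5 % for dusk, each close to the forecast's value. With the step from Q to E struck out both ways, the noon tank gives 96.5 %, which is 35 percentage points higher. Now take the dusk flask, left for 50.0 h. Taken of the full charge, the free share gives 65.8 % as Q, and that flask reads 65.8 %.

(The constants used here are assumed.)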